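**Retrosynthetic overview**

1. Militarinone A ⇐ fluoride deprotection of the SEM/TES-protected pyridine N-oxide 39. C2'=C3' comes from aldol condensation of the 3-acetylpyridine N-oxide 20 with dienal 35; the N–OH comes from N-oxidation of a 2-alkoxypyridine, the C3 acetyl from ortho-lithiation.
2. Ring B (the cis-1,4-dihydroxycyclohexyl ring) is the para-oxygenated benzene ring of the amino acid unit: phenol → para-quinol → hydrogenation → NaBH4.
3. Ring A: 5-aryl-4-hydroxy-2-pyridone 11 ⇐ 5-arylpiperidine-2,4-dione 9 ⇐ radical ring enlargement of the 5-[aryl(phenylselanyl)methyl]pyrrolidine-2,4-dione 8. The plan rests on the N1–C6H=C5–C4(OH) edge of ring A: N1, C6 and C5 are N, Cα and Cβ of a tyrosine unit, and C4 is the ring ketone of a tetramic acid that has to move from Cα to Cβ (C4–C5 made, C4–C6 broken).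
4. 8 ⇐ PhSeH addition to the 5-arylidene tetramic acid 7 ⇐ dehydrotyrosine acid 4 + Meldrum's acid 5; 4 ⇐ phosphonoglycinate 1 + aldehyde 2. Ring order: five-membered lactam (step 3), enlarged to six-membered (step 5), aromatised (step 7); ring B is never closed, only reduced (steps 10–12).
5. Dienal 35 ⇐ two Wittig homologations of (2R,4R)-2,4-dimethylhexanal, whose two methyl centres both come from Evans alkylations of the same (S)-propionyl oxazolidinone 21 with triflates.

Key step: step 5

Remark on the chemistry: the side-chain centres read from the structure are (8'R,10'R) with 1,3-syn methyl groups, and the two ring B hydroxyls are cis. SEM = [2-(trimethylsilyl)ethoxy]methyl (SEMO = SEM–O–), TES = triethylsilyl (TESO = TES–O–). Primed locants belong to the acyl chain. Compounds 8–10 and 37 are carried as stereoisomer mixtures because those centres are erased later.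

**Route**

Step 1
Reactants: 1 methyl 2-[(tert-butoxycarbonyl)amino]-2-(dimethoxyphosphoryl)acetate; 2 4-(benzyloxy)benzaldehyde
Product: 3 methyl (2Z)-3-[4-(benzyloxy)phenyl]-2-[(tert-butoxycarbonyl)amino]prop-2-enoate
Conditions: DBU, CH2Cl2, 0 °C → rt
Reagents that add atoms: none
Why: Horner–Wadsworth–Emmons olefination of a phosphonoglycinate with an aromatic aldehyde, which is known to favour the Z-dehydroamino ester; the alkene geometry has no consequence later.

Step 2
Reactants: 3 methyl (2Z)-3-[4-(benzyloxy)phenyl]-2-[(tert-butoxycarbonyl)amino]prop-2-enoate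
Product: 4 (2Z)-3-[4-(benzyloxy)phenyl]-2-[(tert-butoxycarbonyl)amino]prop-2-enoic acid
Conditions: LiOH·H2O, THF/MeOH/H2O, rt; then 1 M HCl to pH 3
Reagents that add atoms: lithium hydroxide (LiOH), [Li+].[OH-]
Why: Saponification of a methyl ester; the carbamate and the benzyl ether are stable to LiOH.

Step 3
Reactants: 4 (2Z)-3-[4-(benzyloxy)phenyl]-2-[(tert-butoxycarbonyl)amino]prop-2-enoic acid; 5 2,2-dimethyl-1,3-dioxane-4,6-dione (Meldrum's acid)
Product: 7 tert-butyl (5Z)-5-[4-(benzyloxy)benzylidene]-2,4-dioxopyrrolidine-1-carboxylate, via acyl Meldrum's acid 6 (not isolated)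
Conditions: EDC·HCl, DMAP, CH2Cl2, 0 °C → rt; aq. KHSO4 wash; then EtOAc, reflux
Reagents that add atoms: none
Why: Meldrum's acid route to N-Boc tetramic acids (carbodiimide C-acylation of 5, then thermal loss of acetone and CO2 to an acylketene that the carbamate N–H traps to close the five-membered lactam), run here on a dehydroamino acid so that the exocyclic C5=C bond is already in place.

Step 4
Reactants: 7 tert-butyl (5Z)-5-[4-(benzyloxy)benzylidene]-2,4-dioxopyrrolidine-1-carboxylate
Product: 8 tert-butyl 2-{[4-(benzyloxy)phenyl](phenylselanyl)methyl}-3,5-dioxopyrrolidine-1-carboxylate (racemic diastereomer mixture)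
Conditions: PhSeH, cat. AcOH, degassed CH2Cl2, 0 °C → rt, dark; volatiles removed, used without chromatography
Reagents that add atoms: benzeneselenol, [SeH]c1ccccc1
Why: Conjugate (1,4) addition of a selenol to an ene-dione whose nitrogen carries two acyl groups, the arrangement known to make β-aryl dehydroamino carbonyl compounds accept soft nucleophiles; selenium adds to the benzylic carbon, relief of allylic strain between the Boc group and the aryl ring favours the adduct, and the absence of base keeps the acidic dione out of its unreactive enolate and blocks E1cB reversal, while both new centres are left uncontrolled because step 5 erases them.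

Step 5
Reactants: 8 tert-butyl 2-{[4-(benzyloxy)phenyl](phenylselanyl)methyl}-3,5-dioxopyrrolidine-1-carboxylate
Product: 9 tert-butyl 5-[4-(benzyloxy)phenyl]-2,4-dioxopiperidine-1-carboxylate (racemic)
Conditions: Bu3SnH and AIBN in PhH added by syringe pump over 8 h to 8 in refluxing PhH (0.005 M), 80 °C
Reagents that add atoms: none
Why: Proposed new method: Bu3Sn• removes the PhSe group of 8 and the resulting secondary benzylic radical adds 3-exo-trig to the neighbouring ring ketone (in benzene the N-Boc dione should sit mainly as the keto tautomer) to give a cyclopropyloxyl radical. β-Scission of the bond between the former ketone carbon and the nitrogen-bearing carbon then gives the ring-enlarged radical next to the carbamate nitrogen, which takes hydrogen from Bu3SnH to give 9. The closest known reaction type is the Dowd–Beckwith one-carbon ring expansion of 2-(halomethyl) cyclic β-keto esters by radical 1,2-acyl shift, from which this case differs in that the starting radical is benzylic and the product radical is α-amido instead of primary and ester-stabilised. The six-membered ring is therefore not closed directly but arises from the 3-exo-trig closure onto C=O followed by opening of the three-membered ring, which forms the C4–C5 bond of the future pyridone. No stereocentre has to be controlled, since the two centres of 8 are erased and the new C5 centre of 9 is formed as a racemate that disappears on aromatisation in step 7. The selectivity needed is rearrangement ahead of direct reduction of the benzylic radical; it should be secured by the slow hydrogen abstraction of a stabilised benzylic radical, by the faster capture of the less stabilised α-amido radical (which drains even an unfavourable radical equilibrium towards 9), by the contiguous radical carbon, ketone and N-bearing carbon with release of five-ring strain, and by the low stannane concentration.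

Step 6
Reactants: 9 tert-butyl 5-[4-(benzyloxy)phenyl]-2,4-dioxopiperidine-1-carboxylate
Product: 10 5-[4-(benzyloxy)phenyl]piperidine-2,4-dione (racemic)
Conditions: TFA, CH2Cl2, 0 °C → rt
Reagents that add atoms: none
Why: Acidolysis of the tert-butyl carbamate with loss of isobutene and CO2; the benzyl ether and the β-keto lactam are stable to TFA.

Step 7
Reactants: 10 5-[4-(benzyloxy)phenyl]piperidine-2,4-dione
Product: 11 5-[4-(benzyloxy)phenyl]-4-hydroxypyridin-2(1H)-one
Conditions: DDQ, 1,4-dioxane, 80 °C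
Reagents that add atoms: none
Why: Quinone dehydrogenation of a dihydropyridone: DDQ abstracts hydride from C6 of the aryl-conjugated enol and proton loss gives the aromatic 4-hydroxy-2-pyridone, aromatisation being the driving force; the C5 centre is erased.

Step 8
Reactants: 11 5-[4-(benzyloxy)phenyl]-4-hydroxypyridin-2(1H)-one
Product: 12 5-[4-(benzyloxy)phenyl]-2,4-bis(SEMO)pyridine
Conditions: SEMCl, Ag2CO3, toluene, rt → 50 °C, dark
Reagents that add atoms: [2-(trimethylsilyl)ethoxy]methyl chloride, C[Si](C)(C)CCOCCl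
Why: O-Alkylation of a pyridone silver salt (Ag2CO3 steers the ambident lactam to oxygen at C2 and the C4 hydroxyl is alkylated as well), which gives a 2,4-dialkoxypyridine with a free ring nitrogen for later N-oxidation and two fluoride-labile acetals.

Step 9
Reactants: 12 5-[4-(benzyloxy)phenyl]-2,4-bis(SEMO)pyridine
Product: 13 4-[4,6-bis(SEMO)pyridin-3-yl]phenol
Conditions: H2 (1 atm), 10% Pd/C, EtOAc/EtOH, rt
Reagents that add atoms: none
Why: Hydrogenolysis of the benzyl aryl ether over Pd/C; the SEM acetals and the pyridine ring are inert at one atmosphere of H2.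

Step 10
Reactants: 13 4-[4,6-bis(SEMO)pyridin-3-yl]phenol
Product: 14 4-[4,6-bis(SEMO)pyridin-3-yl]-4-hydroxycyclohexa-2,5-dien-1-one
Conditions: PhI(OAc)2, MeCN/H2O (3:1), 0 °C
Reagents that add atoms: water, O
Why: Oxidative dearomatisation of a para-substituted phenol with a trivalent iodine reagent: the phenoxenium ion, stabilised at the para carbon by the dialkoxypyridyl group, is captured there by water to give the para-quinol, and no stereocentre arises because the dienone is symmetric.

Step 11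
Reactants: 14 4-[4,6-bis(SEMO)pyridin-3-yl]-4-hydroxycyclohexa-2,5-dien-1-one
Product: 15 4-[4,6-bis(SEMO)pyridin-3-yl]-4-hydroxycyclohexan-1-one
Conditions: H2 (1 atm), 5% Rh/Al2O3, EtOAc, rt
Reagents that add atoms: none
Why: Heterogeneous hydrogenation of both enone C=C bonds; Rh/Al2O3 in a neutral solvent is chosen because it saturates quinols with little hydrogenolysis of the tertiary doubly allylic C–O bond.

Step 12
Reactants: 15 4-[4,6-bis(SEMO)pyridin-3-yl]-4-hydroxycyclohexan-1-one
Product: 16 cis-1-[4,6-bis(SEMO)pyridin-3-yl]cyclohexane-1,4-diol (both hydroxyls on the same face)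
Conditions: NaBH4, MeOH, −40 °C
Reagents that add atoms: none
Why: Borohydride reduction of a 4,4-disubstituted cyclohexanone: in the chair with the pyridyl group equatorial and the tertiary hydroxyl axial, the small hydride attacks axially and gives the equatorial secondary alcohol, that is, the 1,4-cis diol.

Step 13
Reactants: 16 cis-1-[4,6-bis(SEMO)pyridin-3-yl]cyclohexane-1,4-diol
Product: 17 5-[cis-1,4-bis(TESO)cyclohexyl]-2,4-bis(SEMO)pyridine
Conditions: TESOTf, 2,6-lutidine, CH2Cl2, −78 → −20 °C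
Reagents that add atoms: triethylsilyl trifluoromethanesulfonate, CC[Si](CC)(CC)OS(=O)(=O)C(F)(F)F
Why: Silyl triflate silylation protects the secondary and the hindered tertiary alcohol in one operation, and excess 2,6-lutidine at low temperature keeps the SEM acetals intact.

Step 14
Reactants: 17 5-[cis-1,4-bis(TESO)cyclohexyl]-2,4-bis(SEMO)pyridine
Product: 19 1-{5-[cis-1,4-bis(TESO)cyclohexyl]-2,4-bis(SEMO)pyridin-3-yl}ethan-1-one, via 3-lithiopyridine 18 (not isolated)
Conditions: n-BuLi, THF, −78 → −40 °C; then MeC(O)N(OMe)Me, −78 → 0 °C; aq. NH4Cl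
Reagents that add atoms: N-methoxy-N-methylacetamide, CON(C)C(C)=O
Why: Directed ortho-metalation: C3–H lies between two alkoxymethoxy groups that both coordinate lithium and is removed selectively, and the aryllithium is acylated by the Weinreb amide, whose chelated tetrahedral adduct prevents over-addition.

Step 15
Reactants: 19 1-{5-[cis-1,4-bis(TESO)cyclohexyl]-2,4-bis(SEMO)pyridin-3-yl}ethan-1-one
Product: 20 3-acetyl-5-[cis-1,4-bis(TESO)cyclohexyl]-2,4-bis(SEMO)pyridine 1-oxide
Conditions: mCPBA, NaHCO3, CH2Cl2, 0 °C → rt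
Reagents that add atoms: 3-chloroperoxybenzoic acid, OOC(=O)c1cccc(Cl)c1
Why: Peracid N-oxidation of a pyridine; the 4-alkoxy group keeps the nitrogen nucleophilic, no C=C bond is present yet, and NaHCO3 buffers the acid so that acetals and silyl ethers survive.

Step 16
Reactants: 21 (S)-4-benzyl-3-propionyloxazolidin-2-one
Product: 23 (S)-4-benzyl-3-[(R)-2-methylbutanoyl]oxazolidin-2-one, via sodium Z-enolate 22 (not isolated)
Conditions: NaN(SiMe3)2, THF, −78 °C; then EtOTf, −78 → −50 °C
Reagents that add atoms: ethyl trifluoromethanesulfonate, CCOS(=O)(=O)C(F)(F)F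
Why: Evans asymmetric alkylation: the chelated sodium Z-enolate is ethylated by the reactive triflate on the face away from the benzyl group, which for the (S)-auxiliary gives the (R) centre that becomes C10'.

Step 17
Reactants: 23 (S)-4-benzyl-3-[(R)-2-methylbutanoyl]oxazolidin-2-one
Product: 24 (R)-2-methylbutan-1-ol
Conditions: LiBH4, H2O (1 equiv), Et2O, 0 °C; careful distillation
Reagents that add atoms: none
Why: Reductive cleavage of the imide with LiBH4, which attacks the exocyclic carbonyl and releases the auxiliary without touching the α-centre.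

Step 18
Reactants: 24 (R)-2-methylbutan-1-ol
Product: 25 (R)-2-methylbutyl trifluoromethanesulfonate
Conditions: Tf2O, pyridine, CH2Cl2, −78 → −30 °C; pentane, short silica pad; used at once
Reagents that add atoms: trifluoromethanesulfonic anhydride, O=S(=O)(OS(=O)(=O)C(F)(F)F)C(F)(F)F
Why: Triflation of a primary alcohol, needed because a β-branched alkyl halide is too unreactive towards imide enolates.

Step 19
Reactants: 21 (S)-4-benzyl-3-propionyloxazolidin-2-one; 25 (R)-2-methylbutyl trifluoromethanesulfonate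
Product: 27 (S)-4-benzyl-3-[(2R,4R)-2,4-dimethylhexanoyl]oxazolidin-2-one, via lithium Z-enolate 26 (not isolated)
Conditions: LiN(i-Pr)2 (commercial solution), THF, −78 °C; then 25, −78 → −20 °C
Reagents that add atoms: none
Why: Second Evans alkylation, now of the chelated lithium Z-enolate with a primary alkyl triflate; the lithium enolate is chosen because it tolerates the warming that the β-branched electrophile needs, and the auxiliary again directs attack to the face away from the benzyl group and sets C8' as (R), which with the (R) centre of 25 gives the 1,3-syn dimethyl array.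

Step 20
Reactants: 27 (S)-4-benzyl-3-[(2R,4R)-2,4-dimethylhexanoyl]oxazolidin-2-one
Product: 28 (2R,4R)-2,4-dimethylhexan-1-ol
Conditions: LiBH4, H2O (1 equiv), Et2O, 0 °C
Reagents that add atoms: none
Why: LiBH4 cleavage of the imide to the primary alcohol with recovery of the auxiliary and no epimerisation.

Step 21
Reactants: 28 (2R,4R)-2,4-dimethylhexan-1-ol
Product: 30 ethyl (2E,4R,6R)-2,4,6-trimethyloct-2-enoate, via (2R,4R)-2,4-dimethylhexanal 29 (not isolated)
Conditions: Dess–Martin periodinane, Ph3P=C(Me)CO2Et, CH2Cl2, rt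
Reagents that add atoms: ethyl 2-(triphenyl-λ5-phosphanylidene)propanoate, CCOC(=O)C(C)=P(c1ccccc1)(c1ccccc1)c1ccccc1
Why: Dess–Martin oxidation in the presence of a stabilised ylide, so that the epimerisable α-branched aldehyde is consumed as it forms, and the Wittig reaction of the α-methyl ester ylide gives the E-trisubstituted alkene.

Step 22
Reactants: 30 ethyl (2E,4R,6R)-2,4,6-trimethyloct-2-enoate
Product: 31 (2E,4R,6R)-2,4,6-trimethyloct-2-en-1-ol
Conditions: i-Bu2AlH, CH2Cl2, −78 °C; aq. KNaC4H4O6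
Reagents that add atoms: none
Why: i-Bu2AlH reduction of an unsaturated ester to the allylic alcohol by 1,2-hydride delivery.

Step 23
Reactants: 31 (2E,4R,6R)-2,4,6-trimethyloct-2-en-1-ol
Product: 33 ethyl (2E,4E,6R,8R)-4,6,8-trimethyldeca-2,4-dienoate, via (2E,4R,6R)-2,4,6-trimethyloct-2-enal 32 (not isolated)
Conditions: MnO2, Ph3P=CHCO2Et, CH2Cl2, rt → reflux
Reagents that add atoms: ethyl 2-(triphenyl-λ5-phosphanylidene)acetate, CCOC(=O)C=P(c1ccccc1)(c1ccccc1)c1ccccc1
Why: In situ MnO2 oxidation–Wittig sequence: the allylic alcohol is oxidised to the enal, which the stabilised ylide traps to give the E-disubstituted alkene.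

Step 24
Reactants: 33 ethyl (2E,4E,6R,8R)-4,6,8-trimethyldeca-2,4-dienoate
Product: 34 (2E,4E,6R,8R)-4,6,8-trimethyldeca-2,4-dien-1-ol
Conditions: i-Bu2AlH, CH2Cl2, −78 °C; aq. KNaC4H4O6
Reagents that add atoms: none
Why: i-Bu2AlH reduction of the dienoate to the dienol.

Step 25
Reactants: 34 (2E,4E,6R,8R)-4,6,8-trimethyldeca-2,4-dien-1-ol
Product: 35 (2E,4E,6R,8R)-4,6,8-trimethyldeca-2,4-dienal
Conditions: MnO2, CH2Cl2, rt
Reagents that add atoms: none
Why: MnO2 oxidation of an allylic alcohol to the dienal without isomerisation of the diene or the remote stereocentres.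

Step 26
Reactants: 20 3-acetyl-5-[cis-1,4-bis(TESO)cyclohexyl]-2,4-bis(SEMO)pyridine 1-oxide; 35 (2E,4E,6R,8R)-4,6,8-trimethyldeca-2,4-dienal
Product: 37 5-[cis-1,4-bis(TESO)cyclohexyl]-3-[(4E,6E,8R,10R)-3-hydroxy-6,8,10-trimethyldodeca-4,6-dienoyl]-2,4-bis(SEMO)pyridine 1-oxide (mixture of C3' epimers), via lithium enolate 36 (not isolated)
Conditions: LiN(SiMe3)2, THF, −78 °C; then 35, −78 °C; aq. NH4Cl at −78 °C
Reagents that add atoms: none
Why: Directed aldol addition: LiN(SiMe3)2 removes only the methyl ketone proton and the lithium enolate adds 1,2 at low temperature to the dienal, which has no α-hydrogen; the carbinol centre is left uncontrolled because step 27 removes it.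

Step 27
Reactants: 37 5-[cis-1,4-bis(TESO)cyclohexyl]-3-[(4E,6E,8R,10R)-3-hydroxy-6,8,10-trimethyldodeca-4,6-dienoyl]-2,4-bis(SEMO)pyridine 1-oxide
Product: 39 5-[cis-1,4-bis(TESO)cyclohexyl]-3-[(2E,4E,6E,8R,10R)-6,8,10-trimethyldodeca-2,4,6-trienoyl]-2,4-bis(SEMO)pyridine 1-oxide, via β-acetoxy ketone 38 (not isolated)
Conditions: Ac2O, Et3N, cat. DMAP, CH2Cl2, 0 °C; then DBU, 0 °C → rt
Reagents that add atoms: none
Why: Acetylation followed by E1cB elimination of the β-acetoxy ketone with DBU gives the thermodynamically favoured E-enone and completes the all-E trienone; acetic anhydride is used instead of a sulfonyl chloride so that the N-oxide is not activated.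

Step 28
Reactants: 39 5-[cis-1,4-bis(TESO)cyclohexyl]-3-[(2E,4E,6E,8R,10R)-6,8,10-trimethyldodeca-2,4,6-trienoyl]-2,4-bis(SEMO)pyridine 1-oxide
Product: 40 militarinone A, 1,4-dihydroxy-5-(cis-1,4-dihydroxycyclohexyl)-3-[(2E,4E,6E,8R,10R)-6,8,10-trimethyldodeca-2,4,6-trienoyl]pyridin-2(1H)-one
Conditions: Bu4NF, THF, 0 °C → rt; aq. NaH2PO4 (pH 5)
Reagents that add atoms: none
Why: Fluoride-induced global deprotection: attack at silicon cleaves both TES ethers and fragments both SEM acetals with loss of ethene and formaldehyde, helped by the good leaving ability of the 2-oxidopyridine N-oxide and of the acyl-conjugated 4-oxide; the freed 2-hydroxypyridine N-oxide is the tautomer of the 1-hydroxy-2-pyridone, and the absence of acid spares the tertiary alcohol and the trienone.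

**Compound list**

1 | methyl 2-[(tert-butoxycarbonyl)amino]-2-(dimethoxyphosphoryl)acetate (racemic) | COC(=O)C(NC(=O)OC(C)(C)C)P(=O)(OC)OC | starting material
2 | 4-(benzyloxy)benzaldehyde | O=Cc1ccc(OCc2ccccc2)cc1 | starting material
3 | methyl (2Z)-3-[4-(benzyloxy)phenyl]-2-[(tert-butoxycarbonyl)amino]prop-2-enoate | COC(=O)/C(NC(=O)OC(C)(C)C)=C/c1ccc(OCc2ccccc2)cc1 | intermediate
4 | (2Z)-3-[4-(benzyloxy)phenyl]-2-[(tert-butoxycarbonyl)amino]prop-2-enoic acid | OC(=O)/C(NC(=O)OC(C)(C)C)=C/c1ccc(OCc2ccccc2)cc1 | intermediate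
5 | 2,2-dimethyl-1,3-dioxane-4,6-dione (Meldrum's acid) | CC1(C)OC(=O)CC(=O)O1 | starting material
6 | tert-butyl {(1Z)-2-[4-(benzyloxy)phenyl]-1-[(2,2-dimethyl-4,6-dioxo-1,3-dioxan-5-yl)carbonyl]ethenyl}carbamate (acyl Meldrum's acid) | CC1(C)OC(=O)C(C(=O)/C(NC(=O)OC(C)(C)C)=C/c2ccc(OCc3ccccc3)cc2)C(=O)O1 | intermediate (not isolated)
7 | tert-butyl (5Z)-5-[4-(benzyloxy)benzylidene]-2,4-dioxopyrrolidine-1-carboxylate | CC(C)(C)OC(=O)N1C(=O)CC(=O)/C1=C/c2ccc(OCc3ccccc3)cc2 | intermediate
8 | tert-butyl 2-{[4-(benzyloxy)phenyl](phenylselanyl)methyl}-3,5-dioxopyrrolidine-1-carboxylate (racemic diastereomer mixture) | CC(C)(C)OC(=O)N1C(=O)CC(=O)C1C([Se]c1ccccc1)c1ccc(OCc2ccccc2)cc1 | intermediate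
9 | tert-butyl 5-[4-(benzyloxy)phenyl]-2,4-dioxopiperidine-1-carboxylate (racemic) | CC(C)(C)OC(=O)N1CC(C(=O)CC1=O)c1ccc(OCc2ccccc2)cc1 | intermediate
10 | 5-[4-(benzyloxy)phenyl]piperidine-2,4-dione (racemic) | O=C1CC(=O)C(CN1)c1ccc(OCc2ccccc2)cc1 | intermediate
11 | 5-[4-(benzyloxy)phenyl]-4-hydroxypyridin-2(1H)-one | O=c1cc(O)c(c[nH]1)-c1ccc(OCc2ccccc2)cc1 | intermediate
12 | 5-[4-(benzyloxy)phenyl]-2,4-bis{[2-(trimethylsilyl)ethoxy]methoxy}pyridine | C[Si](C)(C)CCOCOc1cc(OCOCC[Si](C)(C)C)c(cn1)-c1ccc(OCc2ccccc2)cc1 | intermediate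
13 | 4-(4,6-bis{[2-(trimethylsilyl)ethoxy]methoxy}pyridin-3-yl)phenol | C[Si](C)(C)CCOCOc1cc(OCOCC[Si](C)(C)C)c(cn1)-c1ccc(O)cc1 | intermediate
14 | 4-(4,6-bis{[2-(trimethylsilyl)ethoxy]methoxy}pyridin-3-yl)-4-hydroxycyclohexa-2,5-dien-1-one | C[Si](C)(C)CCOCOc1cc(OCOCC[Si](C)(C)C)c(cn1)C2(O)C=CC(=O)C=C2 | intermediate
15 | 4-(4,6-bis{[2-(trimethylsilyl)ethoxy]methoxy}pyridin-3-yl)-4-hydroxycyclohexan-1-one | C[Si](C)(C)CCOCOc1cc(OCOCC[Si](C)(C)C)c(cn1)C2(O)CCC(=O)CC2 | intermediate
16 | cis-1-(4,6-bis{[2-(trimethylsilyl)ethoxy]methoxy}pyridin-3-yl)cyclohexane-1,4-diol (hydroxyls cis) | C[Si](C)(C)CCOCOc1cc(OCOCC[Si](C)(C)C)c(cn1)[C@]2(O)CC[C@@H](O)CC2 | intermediate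
17 | 5-[cis-1,4-bis(triethylsilyloxy)cyclohexyl]-2,4-bis{[2-(trimethylsilyl)ethoxy]methoxy}pyridine | C[Si](C)(C)CCOCOc1cc(OCOCC[Si](C)(C)C)c(cn1)[C@]2(O[Si](CC)(CC)CC)CC[C@@H](O[Si](CC)(CC)CC)CC2 | intermediate
18 | 3-lithio derivative of 17 | [Li]c1c(OCOCC[Si](C)(C)C)c([C@]2(O[Si](CC)(CC)CC)CC[C@@H](O[Si](CC)(CC)CC)CC2)cnc1OCOCC[Si](C)(C)C | intermediate (not isolated)
19 | 1-{5-[cis-1,4-bis(triethylsilyloxy)cyclohexyl]-2,4-bis{[2-(trimethylsilyl)ethoxy]methoxy}pyridin-3-yl}ethan-1-one | CC(=O)c1c(OCOCC[Si](C)(C)C)c([C@]2(O[Si](CC)(CC)CC)CC[C@@H](O[Si](CC)(CC)CC)CC2)cnc1OCOCC[Si](C)(C)C | intermediate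
20 | 3-acetyl-5-[cis-1,4-bis(triethylsilyloxy)cyclohexyl]-2,4-bis{[2-(trimethylsilyl)ethoxy]methoxy}pyridine 1-oxide | CC(=O)c1c(OCOCC[Si](C)(C)C)c([C@]2(O[Si](CC)(CC)CC)CC[C@@H](O[Si](CC)(CC)CC)CC2)c[n+]([O-])c1OCOCC[Si](C)(C)C | intermediate
21 | (S)-4-benzyl-3-propionyloxazolidin-2-one | CCC(=O)N1[C@@H](Cc2ccccc2)COC1=O | starting material
22 | sodium (Z)-enolate of 21 | C/C=C(\O[Na])N1[C@@H](Cc2ccccc2)COC1=O | intermediate (not isolated)
23 | (S)-4-benzyl-3-[(R)-2-methylbutanoyl]oxazolidin-2-one | CC[C@@H](C)C(=O)N1[C@@H](Cc2ccccc2)COC1=O | intermediate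
24 | (R)-2-methylbutan-1-ol | CC[C@@H](C)CO | intermediate
25 | (R)-2-methylbutyl trifluoromethanesulfonate | CC[C@@H](C)COS(=O)(=O)C(F)(F)F | intermediate
26 | lithium (Z)-enolate of 21 | C/C=C(\O[Li])N1[C@@H](Cc2ccccc2)COC1=O | intermediate (not isolated)
27 | (S)-4-benzyl-3-[(2R,4R)-2,4-dimethylhexanoyl]oxazolidin-2-one | CC[C@@H](C)C[C@@H](C)C(=O)N1[C@@H](Cc2ccccc2)COC1=O | intermediate
28 | (2R,4R)-2,4-dimethylhexan-1-ol | CC[C@@H](C)C[C@@H](C)CO | intermediate
29 | (2R,4R)-2,4-dimethylhexanal | CC[C@@H](C)C[C@@H](C)C=O | intermediate (not isolated)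
30 | ethyl (2E,4R,6R)-2,4,6-trimethyloct-2-enoate | CC[C@@H](C)C[C@@H](C)/C=C(C)/C(=O)OCC | intermediate
31 | (2E,4R,6R)-2,4,6-trimethyloct-2-en-1-ol | CC[C@@H](C)C[C@@H](C)/C=C(C)/CO | intermediate
32 | (2E,4R,6R)-2,4,6-trimethyloct-2-enal | CC[C@@H](C)C[C@@H](C)/C=C(C)/C=O | intermediate (not isolated)
33 | ethyl (2E,4E,6R,8R)-4,6,8-trimethyldeca-2,4-dienoate | CC[C@@H](C)C[C@@H](C)/C=C(C)/C=C/C(=O)OCC | intermediate
34 | (2E,4E,6R,8R)-4,6,8-trimethyldeca-2,4-dien-1-ol | CC[C@@H](C)C[C@@H](C)/C=C(C)/C=C/CO | intermediate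
35 | (2E,4E,6R,8R)-4,6,8-trimethyldeca-2,4-dienal | CC[C@@H](C)C[C@@H](C)/C=C(C)/C=C/C=O | intermediate
36 | lithium enolate of 20 | [Li]OC(=C)c1c(OCOCC[Si](C)(C)C)c([C@]2(O[Si](CC)(CC)CC)CC[C@@H](O[Si](CC)(CC)CC)CC2)c[n+]([O-])c1OCOCC[Si](C)(C)C | intermediate (not isolated)
37 | 5-[cis-1,4-bis(triethylsilyloxy)cyclohexyl]-3-[(4E,6E,8R,10R)-3-hydroxy-6,8,10-trimethyldodeca-4,6-dienoyl]-2,4-bis{[2-(trimethylsilyl)ethoxy]methoxy}pyridine 1-oxide (C3' epimers) | CC[C@@H](C)C[C@@H](C)/C=C(C)/C=C/C(O)CC(=O)c1c(OCOCC[Si](C)(C)C)c([C@]2(O[Si](CC)(CC)CC)CC[C@@H](O[Si](CC)(CC)CC)CC2)c[n+]([O-])c1OCOCC[Si](C)(C)C | intermediate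
38 | 3-O-acetate of 37 (β-acetoxy ketone) | CC[C@@H](C)C[C@@H](C)/C=C(C)/C=C/C(OC(C)=O)CC(=O)c1c(OCOCC[Si](C)(C)C)c([C@]2(O[Si](CC)(CC)CC)CC[C@@H](O[Si](CC)(CC)CC)CC2)c[n+]([O-])c1OCOCC[Si](C)(C)C | intermediate (not isolated)
39 | 5-[cis-1,4-bis(triethylsilyloxy)cyclohexyl]-3-[(2E,4E,6E,8R,10R)-6,8,10-trimethyldodeca-2,4,6-trienoyl]-2,4-bis{[2-(trimethylsilyl)ethoxy]methoxy}pyridine 1-oxide | CC[C@@H](C)C[C@@H](C)/C=C(C)/C=C/C=C/C(=O)c1c(OCOCC[Si](C)(C)C)c([C@]2(O[Si](CC)(CC)CC)CC[C@@H](O[Si](CC)(CC)CC)CC2)c[n+]([O-])c1OCOCC[Si](C)(C)C | intermediate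
40 | militarinone A | CC[C@@H](C)C[C@@H](C)/C=C(C)/C=C/C=C/C(=O)c1c(O)c([C@]2(O)CC[C@@H](O)CC2)cn(O)c1=O | target

**Totals and risks**

Total step count: 28. Longest linear sequence: 18 steps (steps 1–15 and 26–28); the side-chain branch is 10 steps (16–25) and joins at step 26.

Steps most likely to fail:

1. Step 5 (radical ring enlargement). The benzylic radical may take hydrogen from the stannane before it adds to the ketone, or the cyclopropyloxyl radical may reopen backwards, so that plain deselenation outruns the acyl shift.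
Fallback, known chemistry, setting out from 2 and returning to the route at 9: van Leusen reductive cyanation of 2 (TosMIC, t-BuOK, DME, then MeOH) should give 2-[4-(benzyloxy)phenyl]acetonitrile F1. C-Ethoxycarbonylation (NaH, diethyl carbonate, toluene) then gives ethyl 2-[4-(benzyloxy)phenyl]-2-cyanoacetate F2. Nitrile reduction with in situ protection (NaBH4, NiCl2·6H2O, Boc2O, MeOH) gives ethyl 2-[4-(benzyloxy)phenyl]-3-[(tert-butoxycarbonyl)amino]propanoate F3, and LiOH gives 2-[4-(benzyloxy)phenyl]-3-[(tert-butoxycarbonyl)amino]propanoic acid F4. Coupling with 5 (EDC·HCl, DMAP) gives tert-butyl {2-[4-(benzyloxy)phenyl]-3-(2,2-dimethyl-4,6-dioxo-1,3-dioxan-5-yl)-3-oxopropyl}carbamate F5, which in refluxing EtOAc should close to 9 by the established route from N-Boc β-amino acids to N-Boc piperidine-2,4-diones. The C4–C5 bond is then present from the start as the aryl-bearing carbon of an arylacetic unit and no rearrangement is needed.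

2. Step 4 (selenol addition). The addition may stall because the dione rests as its enol, or the adduct may revert to 7 with loss of PhSeH on concentration.
Fallback setting out from 3 and returning at 8, which puts selenium in before the ring is made: Boc2O/DMAP should convert 3 into methyl (2Z)-3-[4-(benzyloxy)phenyl]-2-[bis(tert-butoxycarbonyl)amino]prop-2-enoate F6, the N,N-diacyl form in which β-aryl dehydroamino esters accept soft nucleophiles. PhSeH with K2CO3 in MeCN then gives methyl 3-[4-(benzyloxy)phenyl]-2-[bis(tert-butoxycarbonyl)amino]-3-(phenylselanyl)propanoate F7. Mg(ClO4)2 in MeCN removes one Boc group to give methyl 3-[4-(benzyloxy)phenyl]-2-[(tert-butoxycarbonyl)amino]-3-(phenylselanyl)propanoate F8, and LiOH gives 3-[4-(benzyloxy)phenyl]-2-[(tert-butoxycarbonyl)amino]-3-(phenylselanyl)propanoic acid F9. Coupling with 5 (EDC·HCl, DMAP) gives tert-butyl {1-[4-(benzyloxy)phenyl]-3-(2,2-dimethyl-4,6-dioxo-1,3-dioxan-5-yl)-3-oxo-1-(phenylselanyl)propan-2-yl}carbamate F10, which should cyclise in refluxing EtOAc to 8, now by the Meldrum's acid procedure on a saturated N-Boc α-amino acid.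

3. Step 10 (para-quinol formation). The electron-rich biaryl may be over-oxidised, water may add ortho instead of para, or the acetic acid released may cleave the SEM acetals.
Fallback setting out from 13 and returning at 14: dye-sensitised photooxygenation of the phenolate (O2, visible light, tetraphenylporphyrin, K2CO3, CHCl3/MeOH, 0 °C) should give 4-(4,6-bis{[2-(trimethylsilyl)ethoxy]methoxy}pyridin-3-yl)-4-hydroperoxycyclohexa-2,5-dien-1-one F11, which Me2S reduces to 14. The oxidant is then singlet oxygen under basic conditions instead of an electrophilic iodine reagent in an acidic medium.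

**Further compounds**

F1 | step 5 | 2-[4-(benzyloxy)phenyl]acetonitrile | N#CCc1ccc(OCc2ccccc2)cc1
F2 | step 5 | ethyl 2-[4-(benzyloxy)phenyl]-2-cyanoacetate (racemic) | CCOC(=O)C(C#N)c1ccc(OCc2ccccc2)cc1
F3 | step 5 | ethyl 2-[4-(benzyloxy)phenyl]-3-[(tert-butoxycarbonyl)amino]propanoate (racemic) | CCOC(=O)C(CNC(=O)OC(C)(C)C)c1ccc(OCc2ccccc2)cc1
F4 | step 5 | 2-[4-(benzyloxy)phenyl]-3-[(tert-butoxycarbonyl)amino]propanoic acid (racemic) | OC(=O)C(CNC(=O)OC(C)(C)C)c1ccc(OCc2ccccc2)cc1
F5 | step 5 | tert-butyl {2-[4-(benzyloxy)phenyl]-3-(2,2-dimethyl-4,6-dioxo-1,3-dioxan-5-yl)-3-oxopropyl}carbamate | CC1(C)OC(=O)C(C(=O)C(CNC(=O)OC(C)(C)C)c2ccc(OCc3ccccc3)cc2)C(=O)O1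
F6 | step 4 | methyl (2Z)-3-[4-(benzyloxy)phenyl]-2-[bis(tert-butoxycarbonyl)amino]prop-2-enoate | COC(=O)/C(N(C(=O)OC(C)(C)C)C(=O)OC(C)(C)C)=C/c1ccc(OCc2ccccc2)cc1
F7 | step 4 | methyl 3-[4-(benzyloxy)phenyl]-2-[bis(tert-butoxycarbonyl)amino]-3-(phenylselanyl)propanoate (stereoisomer mixture) | COC(=O)C(N(C(=O)OC(C)(C)C)C(=O)OC(C)(C)C)C([Se]c1ccccc1)c1ccc(OCc2ccccc2)cc1
F8 | step 4 | methyl 3-[4-(benzyloxy)phenyl]-2-[(tert-butoxycarbonyl)amino]-3-(phenylselanyl)propanoate (stereoisomer mixture) | COC(=O)C(NC(=O)OC(C)(C)C)C([Se]c1ccccc1)c1ccc(OCc2ccccc2)cc1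
F9 | step 4 | 3-[4-(benzyloxy)phenyl]-2-[(tert-butoxycarbonyl)amino]-3-(phenylselanyl)propanoic acid (stereoisomer mixture) | OC(=O)C(NC(=O)OC(C)(C)C)C([Se]c1ccccc1)c1ccc(OCc2ccccc2)cc1
F10 | step 4 | tert-butyl {1-[4-(benzyloxy)phenyl]-3-(2,2-dimethyl-4,6-dioxo-1,3-dioxan-5-yl)-3-oxo-1-(phenylselanyl)propan-2-yl}carbamate | CC1(C)OC(=O)C(C(=O)C(NC(=O)OC(C)(C)C)C([Se]c2ccccc2)c2ccc(OCc3ccccc3)cc2)C(=O)O1
F11 | step 10 | 4-(4,6-bis{[2-(trimethylsilyl)ethoxy]methoxy}pyridin-3-yl)-4-hydroperoxycyclohexa-2,5-dien-1-one | C[Si](C)(C)CCOCOc1cc(OCOCC[Si](C)(C)C)c(cn1)C2(OO)C=CC(=O)C=C2
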